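A leftover of 5.00% of the electrophile at 10 h is what this flask has to reach, and on a logarithmic scale that is a fall of 1.30 powers of ten.

in all of them: electrophile 0.050 M
- violet: nucleophile 3.1 equiv; run made earlier
- flask: time 10 h

violet run (percent of the electrophile charged): time / min: product / % = 5.00: 5.2; 15.0: 10.5; 30.0: 17.2; 40.0: 22.5; 60.0: 28.8

(scatter of a reading: 1 percentage point)

1. the equivalents of nucleophile at which the part of the electrophile that has reacted at 10 h is just 95%

- the amount of nucleophile is what is sought; it is there from the start
- the numbers in the tables scatter by 1 percentage point (one standard deviation)
- a reading or a percentage of product counts all its forms, free or not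
- what has gone from electrophile into another species counts as reacted, even if it can come back

Dividing that fall by the time gives the required pace, the powers of ten of electrophile lost per unit time, 0.130 h⁻¹.

I draw the violet run on the same scale, counting product as electrophile gone, and that is a floor on what has reacted. Over the first 5.00 min the pace is 0.278 h⁻¹, faster than required. Then comes a knee: from 30.0 min to 60.0 min it reads 0.131 h⁻¹, half the start and close to the required pace. I take the start as the pace of the fresh charge, though it rests on one reading with a scatter of 1 percentage point.

Treating the loss as pseudo-first-order in free nucleophile, the required pace asks for 1.45 equiv still free at the end. Adding one nucleophile for each electrophile reacted, which is my assumption here, I commit to 2.40 equiv. The forecast is higher, at 3.4 equiv within 2.9 equiv to 4.6 equiv, from a rate of which its maker wrote “I treat it as simple bimolecular”.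

The flask needs 1.57 equiv, less than my figure.

    electrophile + nucleophile → acid set free + product (k = 0.0567 M⁻¹ min⁻¹)
    nucleophile + acid set free ⇌ protonated nucleophile, settled at all times (K = 2400 M⁻¹)
    2 electrophile → homo dimer (k = 0.0670 M⁻¹ min⁻¹)
    electrophile + product ⇌ idle adduct, settled at all times (K = 940 M⁻¹)

At that charge 52.1% of the electrophile is used at 1.00 h. On the logarithmic scale that first stretch runs at 0.320 h⁻¹, faster than the required pace. Between 5.00 h and 10 h, where used electrophile climbs from 89.3% to the wanted level, the pace is 0.0659 h⁻¹, half the required one.

(Readings and results are calculated with made-up constants; scatter was added.)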